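**Retrosynthetic overview**
- Target 20 ← hydrogenolysis of four benzyl ethers in 19 ← acetylation of the only free OH (8-OH) in 18 ← removal of the 8-O-MOM group from 17.
- The pyranone ring (the only ring built, and built last) ← Algar–Flynn–Oyamada oxidative cyclisation of 2'-hydroxychalcone 14.
- Chalcone 14 ← intermolecular Claisen–Schmidt aldol condensation of acetophenone 11 with 3,4-bis(benzyloxy)benzaldehyde 12; this is the key C–C bond.
- Acetophenone 11 ← directed ortho-lithiation/acetylation of arene 5 between OMOM and OBn, then MOM removal and selective re-protection of the non-chelated 3-OH.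
- Arene 5 ← Baeyer–Villiger oxidation and benzylation of bis-MOM 5-hydroxyvanillin; both aromatic rings are purchased.

Assumption: the target has no stereocentre (it is achiral), so no enantiocontrol is needed; only the E geometry of chalcone 14 has to be set.

**Step 1**
Reactants: 1 3,4-dihydroxy-5-methoxybenzaldehyde
Product: 2 3-methoxy-4,5-bis(methoxymethoxy)benzaldehyde
Conditions: MOMCl (2.6 equiv), i-Pr2NEt (3 equiv), CH2Cl2, 0 °C → rt
Reagents that add atoms: chloromethyl methyl ether (MOMCl), COCCl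
Why: Williamson-type O-alkylation converts both catechol hydroxyls into MOM acetals, which later act as the directing group for lithiation; the aldehyde is untouched and no stereocentre forms.

**Step 2**
Reactants: 2 3-methoxy-4,5-bis(methoxymethoxy)benzaldehyde
Product: 4 3-methoxy-4,5-bis(methoxymethoxy)phenol, via aryl formate 3 (not isolated)
Conditions: mCPBA (1.4 equiv), CH2Cl2, 0 °C → rt; then K2CO3 (cat.), MeOH, rt
Reagents that add atoms: meta-chloroperoxybenzoic acid (mCPBA), OOC(=O)c1cccc(Cl)c1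
Why: Baeyer–Villiger (Dakin-type) oxidation, in which the electron-rich para-alkoxy aryl group migrates in preference to hydride to give the formate, which is methanolysed to the phenol while the MOM ethers survive.

**Step 3**
Reactants: 4 3-methoxy-4,5-bis(methoxymethoxy)phenol
Product: 5 5-(benzyloxy)-1-methoxy-2,3-bis(methoxymethoxy)benzene
Conditions: BnBr (1.2 equiv), K2CO3, DMF, rt
Reagents that add atoms: benzyl bromide, BrCc1ccccc1
Why: Williamson ether synthesis on the only free phenol installs the future 5-O-benzyl group.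

**Step 4**
Reactants: 5 5-(benzyloxy)-1-methoxy-2,3-bis(methoxymethoxy)benzene; 6 N-methoxy-N-methylacetamide
Product: 9 1-[6-(benzyloxy)-4-methoxy-2,3-bis(methoxymethoxy)phenyl]ethan-1-one, via aryllithium 7 (not isolated), via lithium hemiaminal adduct 8 (not isolated)
Conditions: n-BuLi (1.15 equiv), TMEDA, THF, −78 → 0 °C; then 6, −78 °C → rt; H2O
Reagents that add atoms: none
Why: Directed ortho-metalation, in which the chelating MOM acetal (a much stronger director than OMe) steers lithiation to the C–H between OMOM and OBn, followed by Weinreb-amide acylation whose stable chelate 8 prevents over-addition.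

**Step 5**
Reactants: 9 1-[6-(benzyloxy)-4-methoxy-2,3-bis(methoxymethoxy)phenyl]ethan-1-one
Product: 10 1-[6-(benzyloxy)-2,3-dihydroxy-4-methoxyphenyl]ethan-1-one
Conditions: conc. HCl (cat.), MeOH, 50 °C
Reagents that add atoms: none
Why: Acid-catalysed acetal methanolysis removes both MOM groups, while the benzyl ether, methyl ether and ketone are inert to dilute methanolic HCl.

**Step 6**
Reactants: 10 1-[6-(benzyloxy)-2,3-dihydroxy-4-methoxyphenyl]ethan-1-one
Product: 11 1-[6-(benzyloxy)-2-hydroxy-4-methoxy-3-(methoxymethoxy)phenyl]ethan-1-one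
Conditions: MOMCl (1.05 equiv), i-Pr2NEt (1.3 equiv), CH2Cl2, 0 °C
Reagents that add atoms: chloromethyl methyl ether (MOMCl), COCCl
Why: Selective O-alkylation, because the 2-OH is locked in a strong hydrogen bond to the ortho acetyl carbonyl and stays inert under mild amine-base conditions, so only the 3-OH (the future 8-O) is protected.

**Step 7**
Reactants: 11 1-[6-(benzyloxy)-2-hydroxy-4-methoxy-3-(methoxymethoxy)phenyl]ethan-1-one; 12 3,4-bis(benzyloxy)benzaldehyde
Product: 14 (2E)-1-[6-(benzyloxy)-2-hydroxy-4-methoxy-3-(methoxymethoxy)phenyl]-3-[3,4-bis(benzyloxy)phenyl]prop-2-en-1-one, via aldol adduct 13 (not isolated)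
Conditions: KOH (50% aq., excess), EtOH, rt, 36 h; then cold dil. AcOH to pH 6
Reagents that add atoms: none
Why: Claisen–Schmidt crossed aldol condensation of the methyl ketone enolate with the non-enolisable aldehyde, where E1cB dehydration removes the carbinol stereocentre of 13 and gives the thermodynamically favoured E enone.

**Step 8**
Reactants: 14 (2E)-1-[6-(benzyloxy)-2-hydroxy-4-methoxy-3-(methoxymethoxy)phenyl]-3-[3,4-bis(benzyloxy)phenyl]prop-2-en-1-one
Product: 16 5-(benzyloxy)-2-[3,4-bis(benzyloxy)phenyl]-3-hydroxy-7-methoxy-8-(methoxymethoxy)-4H-chromen-4-one, via dihydroflavonol 15 (not isolated)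
Conditions: 30% H2O2, 2 M NaOH, MeOH/THF, 0 °C → rt
Reagents that add atoms: hydrogen peroxide, OO
Why: Algar–Flynn–Oyamada reaction, in which alkaline peroxide oxidises the enone as the 2'-phenoxide closes the ring to the trans-dihydroflavonol, which is dehydrogenated in the flask to the achiral flavonol; the low temperature disfavours aurone formation.

**Step 9**
Reactants: 16 5-(benzyloxy)-2-[3,4-bis(benzyloxy)phenyl]-3-hydroxy-7-methoxy-8-(methoxymethoxy)-4H-chromen-4-one
Product: 17 3,5-bis(benzyloxy)-2-[3,4-bis(benzyloxy)phenyl]-7-methoxy-8-(methoxymethoxy)-4H-chromen-4-one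
Conditions: BnBr (1.5 equiv), K2CO3, DMF, 60 °C
Reagents that add atoms: benzyl bromide, BrCc1ccccc1
Why: Williamson etherification of the only free hydroxyl (3-OH), so that later only the 8-position can be acetylated.

**Step 10**
Reactants: 17 3,5-bis(benzyloxy)-2-[3,4-bis(benzyloxy)phenyl]-7-methoxy-8-(methoxymethoxy)-4H-chromen-4-one
Product: 18 3,5-bis(benzyloxy)-2-[3,4-bis(benzyloxy)phenyl]-8-hydroxy-7-methoxy-4H-chromen-4-one
Conditions: 3 M HCl, MeOH/THF, 45 °C
Reagents that add atoms: none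
Why: Acid-catalysed methanolysis cleaves the aryl MOM acetal far faster than any benzyl ether, exposing the 8-OH alone.

**Step 11**
Reactants: 18 3,5-bis(benzyloxy)-2-[3,4-bis(benzyloxy)phenyl]-8-hydroxy-7-methoxy-4H-chromen-4-one
Product: 19 3,5-bis(benzyloxy)-2-[3,4-bis(benzyloxy)phenyl]-7-methoxy-4-oxo-4H-chromen-8-yl acetate
Conditions: Ac2O (1.5 equiv), pyridine, DMAP (cat.), rt
Reagents that add atoms: acetic anhydride, CC(=O)OC(C)=O
Why: DMAP-catalysed O-acylation of the single free phenol, so no regioselectivity question arises.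

**Step 12**
Reactants: 19 3,5-bis(benzyloxy)-2-[3,4-bis(benzyloxy)phenyl]-7-methoxy-4-oxo-4H-chromen-8-yl acetate
Product: 20 2-(3,4-dihydroxyphenyl)-3,5-dihydroxy-7-methoxy-4-oxo-4H-chromen-8-yl acetate (gossypetin 7-methyl ether 8-acetate)
Conditions: H2 (1 atm), 10% Pd/C, EtOAc/THF, rt
Reagents that add atoms: none
Why: Catalytic hydrogenolysis of the four benzyl ethers in a neutral aprotic medium leaves the aryl acetate and the chromone C2=C3 bond intact, and the acetate cannot migrate because its neighbours are OMe and the ring oxygen.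

**Compound list**
1 | 3,4-dihydroxy-5-methoxybenzaldehyde (5-hydroxyvanillin) | COc1cc(C=O)cc(O)c1O | starting material
2 | 3-methoxy-4,5-bis(methoxymethoxy)benzaldehyde | COCOc1cc(C=O)cc(OC)c1OCOC | intermediate
3 | 3-methoxy-4,5-bis(methoxymethoxy)phenyl formate | COCOc1cc(OC=O)cc(OC)c1OCOC | intermediate
4 | 3-methoxy-4,5-bis(methoxymethoxy)phenol | COCOc1cc(O)cc(OC)c1OCOC | intermediate
5 | 5-(benzyloxy)-1-methoxy-2,3-bis(methoxymethoxy)benzene | COCOc1cc(OCc2ccccc2)cc(OC)c1OCOC | intermediate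
6 | N-methoxy-N-methylacetamide | CC(=O)N(C)OC | starting material
7 | [6-(benzyloxy)-4-methoxy-2,3-bis(methoxymethoxy)phenyl]lithium | COCOc1c([Li])c(OCc2ccccc2)cc(OC)c1OCOC | intermediate
8 | lithium 1-[6-(benzyloxy)-4-methoxy-2,3-bis(methoxymethoxy)phenyl]-1-[methoxy(methyl)amino]ethan-1-olate (racemic) | COCOc1c(C(C)(O[Li])N(C)OC)c(OCc2ccccc2)cc(OC)c1OCOC | intermediate
9 | 1-[6-(benzyloxy)-4-methoxy-2,3-bis(methoxymethoxy)phenyl]ethan-1-one | COCOc1c(C(C)=O)c(OCc2ccccc2)cc(OC)c1OCOC | intermediate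
10 | 1-[6-(benzyloxy)-2,3-dihydroxy-4-methoxyphenyl]ethan-1-one | CC(=O)c1c(OCc2ccccc2)cc(OC)c(O)c1O | intermediate
11 | 1-[6-(benzyloxy)-2-hydroxy-4-methoxy-3-(methoxymethoxy)phenyl]ethan-1-one | CC(=O)c1c(OCc2ccccc2)cc(OC)c(OCOC)c1O | intermediate
12 | 3,4-bis(benzyloxy)benzaldehyde | O=Cc1ccc(OCc2ccccc2)c(OCc2ccccc2)c1 | starting material
13 | 1-[6-(benzyloxy)-2-hydroxy-4-methoxy-3-(methoxymethoxy)phenyl]-3-[3,4-bis(benzyloxy)phenyl]-3-hydroxypropan-1-one (racemic) | COCOc1c(O)c(C(=O)CC(O)c2ccc(OCc3ccccc3)c(OCc3ccccc3)c2)c(OCc2ccccc2)cc1OC | intermediate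
14 | (2E)-1-[6-(benzyloxy)-2-hydroxy-4-methoxy-3-(methoxymethoxy)phenyl]-3-[3,4-bis(benzyloxy)phenyl]prop-2-en-1-one | COCOc1c(O)c(C(=O)/C=C/c2ccc(OCc3ccccc3)c(OCc3ccccc3)c2)c(OCc2ccccc2)cc1OC | intermediate
15 | trans-5-(benzyloxy)-2-[3,4-bis(benzyloxy)phenyl]-3-hydroxy-7-methoxy-8-(methoxymethoxy)-2,3-dihydro-4H-chromen-4-one (racemic; the 2R,3R enantiomer is drawn) | c1cc(c(cc1[C@@H]2[C@H](C(=O)c3c(cc(c(c3O2)OCOC)OC)OCc4ccccc4)O)OCc5ccccc5)OCc6ccccc6 | intermediate
16 | 5-(benzyloxy)-2-[3,4-bis(benzyloxy)phenyl]-3-hydroxy-7-methoxy-8-(methoxymethoxy)-4H-chromen-4-one | COCOc1c(OC)cc(OCc2ccccc2)c2c(=O)c(O)c(-c3ccc(OCc4ccccc4)c(OCc4ccccc4)c3)oc12 | intermediate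
17 | 3,5-bis(benzyloxy)-2-[3,4-bis(benzyloxy)phenyl]-7-methoxy-8-(methoxymethoxy)-4H-chromen-4-one | COCOc1c(OC)cc(OCc2ccccc2)c2c(=O)c(OCc3ccccc3)c(-c3ccc(OCc4ccccc4)c(OCc4ccccc4)c3)oc12 | intermediate
18 | 3,5-bis(benzyloxy)-2-[3,4-bis(benzyloxy)phenyl]-8-hydroxy-7-methoxy-4H-chromen-4-one | COc1cc(OCc2ccccc2)c2c(=O)c(OCc3ccccc3)c(-c3ccc(OCc4ccccc4)c(OCc4ccccc4)c3)oc2c1O | intermediate
19 | 3,5-bis(benzyloxy)-2-[3,4-bis(benzyloxy)phenyl]-7-methoxy-4-oxo-4H-chromen-8-yl acetate | COc1cc(OCc2ccccc2)c2c(=O)c(OCc3ccccc3)c(-c3ccc(OCc4ccccc4)c(OCc4ccccc4)c3)oc2c1OC(C)=O | intermediate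
20 | 2-(3,4-dihydroxyphenyl)-3,5-dihydroxy-7-methoxy-4-oxo-4H-chromen-8-yl acetate (gossypetin 7-methyl ether 8-acetate) | COc1cc(O)c2c(=O)c(O)c(-c3ccc(O)c(O)c3)oc2c1OC(C)=O | target

**Totals**
Total step count: 12. Longest linear sequence: 12 steps (1 → 20); compounds 6 and 12 are purchased and enter at steps 4 and 7.

**Steps most likely to fail, with fallbacks**

Step 4 (lithiation/acylation). The hindered 2,6-dioxygenated aryllithium may enolise amide 6 instead of adding to it, and benzylic metalation of the OBn group can compete. The fallback sets out from 5, which is lithiated to 7 as before, and replaces the acyl substitution by carbonyl addition plus oxidation. Adding acetaldehyde (THF, −78 °C) gives the carbinol 1-[6-(benzyloxy)-4-methoxy-2,3-bis(methoxymethoxy)phenyl]ethan-1-ol F1 (racemic). Dess–Martin periodinane (CH2Cl2, NaHCO3, rt) then oxidises it to ketone 9, where the route resumes.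

Step 8 (Algar–Flynn–Oyamada). A 6'-alkoxy group on the chalcone is known to divert part of the material to the aurone. The fallback sets out from chalcone 14 and separates ring closure from C3 oxygenation. NaOAc in refluxing EtOH cyclises it to the flavanone 5-(benzyloxy)-2-[3,4-bis(benzyloxy)phenyl]-7-methoxy-8-(methoxymethoxy)-2,3-dihydro-4H-chromen-4-one F2 (racemic). I2 in pyridine at 90 °C dehydrogenates this to the flavone 5-(benzyloxy)-2-[3,4-bis(benzyloxy)phenyl]-7-methoxy-8-(methoxymethoxy)-4H-chromen-4-one F3. Dimethyldioxirane (acetone/CH2Cl2, 0 °C) gives the epoxide 5-(benzyloxy)-2-[3,4-bis(benzyloxy)phenyl]-2,3-epoxy-7-methoxy-8-(methoxymethoxy)chroman-4-one F4 (racemic, not isolated), which ring-opens and tautomerises on a trace of TsOH or on silica to flavonol 16.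

Step 10 (MOM removal). The chelated 5-O-benzyl ether is the most acid-labile benzyl group and may be lost together with the MOM group. The fallback sets out from 17 and makes that loss deliberate. Conc. HCl/AcOH at 60 °C removes both groups and gives 3-(benzyloxy)-2-[3,4-bis(benzyloxy)phenyl]-5,8-dihydroxy-7-methoxy-4H-chromen-4-one F5. Ac2O (1.05 equiv) in pyridine at 0 °C acetylates only the 8-OH, because the 5-OH is tied up in a hydrogen bond to C4=O, giving 3-(benzyloxy)-2-[3,4-bis(benzyloxy)phenyl]-5-hydroxy-7-methoxy-4-oxo-4H-chromen-8-yl acetate F6. Hydrogenolysis (H2, Pd/C, EtOAc/THF) of the three remaining benzyl ethers gives target 20 directly.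

**Further compounds**
F1 | step 4 | 1-[6-(benzyloxy)-4-methoxy-2,3-bis(methoxymethoxy)phenyl]ethan-1-ol (racemic) | CC(O)c1c(OCc2ccccc2)cc(OC)c(OCOC)c1OCOC
F2 | step 8 | 5-(benzyloxy)-2-[3,4-bis(benzyloxy)phenyl]-7-methoxy-8-(methoxymethoxy)-2,3-dihydro-4H-chromen-4-one (racemic) | COCOc1c(OC)cc(OCc2ccccc2)c2c1OC(c1ccc(OCc3ccccc3)c(OCc3ccccc3)c1)CC2=O
F3 | step 8 | 5-(benzyloxy)-2-[3,4-bis(benzyloxy)phenyl]-7-methoxy-8-(methoxymethoxy)-4H-chromen-4-one | COCOc1c(OC)cc(OCc2ccccc2)c2c(=O)cc(-c3ccc(OCc4ccccc4)c(OCc4ccccc4)c3)oc12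
F4 | step 8 | 5-(benzyloxy)-2-[3,4-bis(benzyloxy)phenyl]-2,3-epoxy-7-methoxy-8-(methoxymethoxy)chroman-4-one (racemic) | COCOc1c(OC)cc(OCc2ccccc2)c2c1OC1(c3ccc(OCc4ccccc4)c(OCc4ccccc4)c3)OC1C2=O
F5 | step 10 | 3-(benzyloxy)-2-[3,4-bis(benzyloxy)phenyl]-5,8-dihydroxy-7-methoxy-4H-chromen-4-one | COc1cc(O)c2c(=O)c(OCc3ccccc3)c(-c3ccc(OCc4ccccc4)c(OCc4ccccc4)c3)oc2c1O
F6 | step 10 | 3-(benzyloxy)-2-[3,4-bis(benzyloxy)phenyl]-5-hydroxy-7-methoxy-4-oxo-4H-chromen-8-yl acetate | COc1cc(O)c2c(=O)c(OCc3ccccc3)c(-c3ccc(OCc4ccccc4)c(OCc4ccccc4)c3)oc2c1OC(C)=O
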